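The pyrrole is cut at N1–C5 and read back to an acyclic chain. C4 and C5 carry only hydrogen, so they can come from a terminal ethynyl group. C3, which holds the tricosyl chain, becomes a tertiary propargylic carbinol. C2 becomes the sulfonamide-bearing α-carbon of a glycine ester whose carboxyl is the latent formyl group. One silver-catalysed operation closes the only ring by 5-endo-dig hydroamination and aromatises it by loss of water across C2–C3, which fixes the 2,3-substitution pattern without any regiochemical choice. The precursor, ethyl 3-ethynyl-3-hydroxy-2-(tosylamino)hexacosanoate, arises from a glycinate aldol addition to a silyl ynone made from tetracosanoic acid.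

Key step: step 5

Assumption: the target has no stereocentre and step 5 flattens C2 and C3, so compounds 9, 10 and 11 are carried as racemic mixtures of both diastereomers and drawn without stereodescriptors.

Step 1
Reactants: 1 tetracosanoic acid; 2 bis(trimethylsilyl)acetylene
Product: 4 1-(trimethylsilyl)hexacos-1-yn-3-one, via tetracosanoyl chloride 3 (not isolated)
Conditions: (COCl)2, DMF (cat.), CH2Cl2, rt to 35 °C, evaporate; then 2, AlCl3 (1.1 equiv), CH2Cl2, 0 °C; ice/dilute HCl
Reagents that add atoms: oxalyl chloride, O=C(Cl)C(=O)Cl (its chlorine is held by 3 only and leaves again on the way to 4)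
Why: Vilsmeier-type activation gives the acyl chloride, whose AlCl3-generated acylium ion replaces one Me3Si group of the alkyne (Friedel–Crafts-type ipso-acylation of an alkynylsilane directed by the β-silyl effect), and the second silyl group should stay because the ynone formed is deactivated.

Step 2
Reactants: 5 glycine ethyl ester hydrochloride
Product: 6 ethyl N-tosylglycinate
Conditions: TsCl (1.05 equiv), Et3N (2.2 equiv), CH2Cl2, 0 °C to rt
Reagents that add atoms: p-toluenesulfonyl chloride, Cc1ccc(cc1)S(=O)(=O)Cl
Why: N-sulfonylation of the liberated primary amine (Schotten–Baumann-type reaction with an amine base) stops at the monosulfonamide, which later acidifies the glycine unit for enolisation and serves as the nucleophile of the ring closure.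

Step 3
Reactants: 6 ethyl N-tosylglycinate; 4 1-(trimethylsilyl)hexacos-1-yn-3-one
Product: 9 ethyl 3-hydroxy-2-(tosylamino)-3-[(trimethylsilyl)ethynyl]hexacosanoate (racemic diastereomer mixture), via dilithium enolate 7 (not isolated), via divalent tin enolate 8 (not isolated)
Conditions: LiN(i-Pr)2 (2.2 equiv), THF, −78 °C; SnCl2 (anhydrous, 2.2 equiv), −78 °C; then 4 in dilute THF, −78 to −40 °C; pH 7 buffer
Reagents that add atoms: LiN(i-Pr)2, [Li]N(C(C)C)C(C)C (lithium in 7 only); SnCl2, Cl[Sn]Cl (tin in 8 only)
Why: Double deprotonation and transmetalation give an N,O-chelated divalent tin enolate that is nucleophilic but weakly basic, so the aldol addition should go 1,2 to the ketone instead of deprotonating its α-methylene or attacking the silyl-shielded alkyne terminus, and the two new stereocentres (C2, C3) need no control because step 5 erases both.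

Step 4
Reactants: 9 ethyl 3-hydroxy-2-(tosylamino)-3-[(trimethylsilyl)ethynyl]hexacosanoate
Product: 10 ethyl 3-ethynyl-3-hydroxy-2-(tosylamino)hexacosanoate (racemic diastereomer mixture)
Conditions: n-Bu4NF (1.2 equiv), AcOH (1.2 equiv), THF, 0 °C
Reagents that add atoms: none
Why: Fluoride-induced protodesilylation of the C(sp)–Si bond is fast, and the acetic acid buffer keeps alkoxide and sulfonamide anion concentrations too low for retro-aldol cleavage, while the alcohol-free medium excludes ester exchange.

Step 5
Reactants: 10 ethyl 3-ethynyl-3-hydroxy-2-(tosylamino)hexacosanoate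
Product: 12 ethyl 1-tosyl-3-tricosyl-1H-pyrrole-2-carboxylate, via 3-hydroxy-2,3-dihydropyrrole 11 (not isolated)
Conditions: AgNO3 on SiO2 (10 wt %, 0.1 equiv Ag), CH2Cl2, rt, dark; filter; then PPTS (5 mol %), CH2Cl2, rt
Reagents that add atoms: none
Why: Monovalent silver dispersed on silica binds the terminal C4≡C5 triple bond as a soft π-acid, the sulfonamide nitrogen adds anti to C5, and protodemetalation releases the cyclic enesulfonamide 11 and the catalyst. The closest known reaction type is the silver- or gold-catalysed cycloisomerisation of 3-hydroxy-2-sulfonamido-4-alkynes to pyrroles, that is, an intramolecular alkyne hydroamination followed by dehydration. The one ring formed closes at N1–C5 in the 5-endo-dig mode, whereas attack at C4 would be a strained 4-exo-dig closure. In 11 the tertiary C3 hydroxyl is allylic to the electron-rich C4=C5 bond and C2–H is acidified by the ester, so silica and the trace of PPTS remove water across C2–C3 and aromatisation makes the loss irreversible. No stereocentre has to be controlled, since C2 and C3 both end as sp2 ring carbons and the diastereomers of 10 converge on one product. The selectivity required is nitrogen attack ahead of Meyer–Schuster rearrangement or ionisation of the propargylic alcohol, and it is secured by the near-neutral aprotic medium of the metal stage, by the nitrogen sitting three atoms away from an unhindered terminal alkyne carbon, and by adding the acid only after the alkyne is consumed.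

Step 6
Reactants: 12 ethyl 1-tosyl-3-tricosyl-1H-pyrrole-2-carboxylate
Product: 13 (1-tosyl-3-tricosyl-1H-pyrrol-2-yl)methanol
Conditions: i-Bu2AlH (2.5 equiv), CH2Cl2, −40 to 0 °C; aq. potassium sodium tartrate
Reagents that add atoms: none
Why: Hydride reduction of the ester with i-Bu2AlH should stop cleanly at the primary alcohol, because the electron-withdrawing tosyl group still on nitrogen blocks azafulvene formation, which in an N–H pyrrole opens the way to over-reduction to a 2-methyl group and to self-condensation.

Step 7
Reactants: 13 (1-tosyl-3-tricosyl-1H-pyrrol-2-yl)methanol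
Product: 14 1-tosyl-3-tricosyl-1H-pyrrole-2-carbaldehyde
Conditions: activated MnO2 (15 equiv), CH2Cl2, rt
Reagents that add atoms: none
Why: Heterogeneous MnO2 oxidation is selective for the pyrrolylic (benzylic-type) alcohol and stops at the aldehyde because no hydrate can form in the dry medium.

Step 8
Reactants: 14 1-tosyl-3-tricosyl-1H-pyrrole-2-carbaldehyde
Product: 15 3-tricosyl-1H-pyrrole-2-carbaldehyde (target)
Conditions: NaOH (2 M aq., 3 equiv), 1,4-dioxane, rt to 40 °C
Reagents that add atoms: none
Why: In this alkaline hydrolysis of an N-sulfonylpyrrole, hydroxide attacks sulfur and expels the stabilised 2-formylpyrrolide; the aldehyde cannot enolise, the alcohol-free medium forms no alkyl tosylate that could alkylate nitrogen, and the product is a robust vinylogous formamide.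

Compound list
1 | tetracosanoic acid (lignoceric acid) | CCCCCCCCCCCCCCCCCCCCCCCC(=O)O | starting material
2 | bis(trimethylsilyl)acetylene | C[Si](C)(C)C#C[Si](C)(C)C | starting material
3 | tetracosanoyl chloride | CCCCCCCCCCCCCCCCCCCCCCCC(=O)Cl | intermediate
4 | 1-(trimethylsilyl)hexacos-1-yn-3-one | CCCCCCCCCCCCCCCCCCCCCCCC(=O)C#C[Si](C)(C)C | intermediate
5 | glycine ethyl ester hydrochloride | Cl.NCC(=O)OCC | starting material
6 | ethyl N-tosylglycinate | CCOC(=O)CNS(=O)(=O)c1ccc(C)cc1 | intermediate
7 | dilithium N,O-dianion (ester enolate and sulfonamide anion) of ethyl N-tosylglycinate | [Li]OC(OCC)=CN([Li])S(=O)(=O)c1ccc(C)cc1 | intermediate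
8 | N,O-chelated divalent tin enolate of ethyl N-tosylglycinate (five-membered Sn–O–C=C–N chelate) | CCOC1=CN(S(=O)(=O)c2ccc(C)cc2)[Sn]O1 | intermediate
9 | ethyl 3-hydroxy-2-(tosylamino)-3-[(trimethylsilyl)ethynyl]hexacosanoate, racemic, both diastereomers | CCCCCCCCCCCCCCCCCCCCCCCC(O)(C#C[Si](C)(C)C)C(NS(=O)(=O)c1ccc(C)cc1)C(=O)OCC | intermediate
10 | ethyl 3-ethynyl-3-hydroxy-2-(tosylamino)hexacosanoate, racemic, both diastereomers | CCCCCCCCCCCCCCCCCCCCCCCC(O)(C#C)C(NS(=O)(=O)c1ccc(C)cc1)C(=O)OCC | intermediate
11 | ethyl 3-hydroxy-1-tosyl-3-tricosyl-2,3-dihydro-1H-pyrrole-2-carboxylate, racemic, both diastereomers | CCCCCCCCCCCCCCCCCCCCCCCC1(O)C=CN(S(=O)(=O)c2ccc(C)cc2)C1C(=O)OCC | intermediate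
12 | ethyl 1-tosyl-3-tricosyl-1H-pyrrole-2-carboxylate | CCCCCCCCCCCCCCCCCCCCCCCc1ccn(S(=O)(=O)c2ccc(C)cc2)c1C(=O)OCC | intermediate
13 | (1-tosyl-3-tricosyl-1H-pyrrol-2-yl)methanol | CCCCCCCCCCCCCCCCCCCCCCCc1ccn(S(=O)(=O)c2ccc(C)cc2)c1CO | intermediate
14 | 1-tosyl-3-tricosyl-1H-pyrrole-2-carbaldehyde | CCCCCCCCCCCCCCCCCCCCCCCc1ccn(S(=O)(=O)c2ccc(C)cc2)c1C=O | intermediate
15 | 3-tricosyl-1H-pyrrole-2-carbaldehyde | CCCCCCCCCCCCCCCCCCCCCCCc1cc[nH]c1C=O | target

Total step count: 8 (step 1 is a telescoped two-stage operation).
Longest linear sequence: 7 (steps 1, 3, 4, 5, 6, 7, 8 from tetracosanoic acid); step 2 is a one-step side branch.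

Steps most likely to fail

1. Step 5.
- What may go wrong: deprotonative metalation of the terminal alkyne could take silver out of the catalytic cycle. A 1,3-shift of the propargylic hydroxyl in the Meyer–Schuster sense could compete. The sequence could also stall before the loss of water.
- Fallback, from 10 back to 12: π-acid catalysis is replaced by a stoichiometric iodonium-induced closure. I2 and NaHCO3 in MeCN/CH2Cl2 should effect a 5-endo-dig iodoamination to ethyl 3-hydroxy-4-iodo-1-tosyl-3-tricosyl-2,3-dihydro-1H-pyrrole-2-carboxylate F1. Catalytic p-toluenesulfonic acid in CH2Cl2 should dehydrate this to ethyl 4-iodo-1-tosyl-3-tricosyl-1H-pyrrole-2-carboxylate F2. Hydrogenolysis of the C4–iodine bond (H2, Pd on carbon, Et3N, EtOAc) then returns 12.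

2. Step 3.
- What may go wrong: proton transfer from the α-methylene of the ynone to the enolate, conjugate addition at the alkyne terminus, crystallisation of the waxy ketone out of cold THF, or reversal of the addition on warming.
- Fallback, from 4 back to 9: no glycine enolate is used. The C2–C3 bond is made as an alkene at room temperature and both heteroatoms are installed afterwards.
  - Horner–Wadsworth–Emmons olefination of 4 with triethyl phosphonoacetate (NaH, THF) should give ethyl 3-[(trimethylsilyl)ethynyl]hexacos-2-enoate F3, whose double-bond geometry is irrelevant.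
  - Alkene-selective dihydroxylation (OsO4 cat., N-methylmorpholine N-oxide, THF/t-BuOH/H2O) gives ethyl 2,3-dihydroxy-3-[(trimethylsilyl)ethynyl]hexacosanoate F4.
  - SOCl2/Et3N ties the diol up as the cyclic sulfite ethyl 5-tricosyl-5-[(trimethylsilyl)ethynyl]-1,3,2-dioxathiolane-4-carboxylate 2-oxide F5.
  - NaN3 in DMF opens it at the ester-activated secondary carbon C2 and, after aqueous acid, gives ethyl 2-azido-3-hydroxy-3-[(trimethylsilyl)ethynyl]hexacosanoate F6.
  - Staudinger reduction (PPh3, THF/H2O) gives ethyl 2-amino-3-hydroxy-3-[(trimethylsilyl)ethynyl]hexacosanoate F7.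
  - Sulfonylation with TsCl/Et3N delivers 9.

3. Step 4.
- What may go wrong: retro-aldol cleavage of the tertiary β-hydroxy ester if fluoride or the transient acetylide acts as a base faster than the buffer protonates it.
- Fallback, from 4 back to 10: the desilylation is moved ahead of the carbon–carbon bond formation, to a stage where no aldol linkage exists. Aqueous Na2B4O7 in MeOH/THF should strip the silyl group from 4 to give hexacos-1-yn-3-one F8. The divalent tin enolate 8, generated as in step 3, is then added to F8 at −78 °C under kinetic 1,2-control to give 10 directly.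

Further compounds
F1 | step 5 | ethyl 3-hydroxy-4-iodo-1-tosyl-3-tricosyl-2,3-dihydro-1H-pyrrole-2-carboxylate (diastereomer mixture) | CCCCCCCCCCCCCCCCCCCCCCCC1(O)C(I)=CN(S(=O)(=O)c2ccc(C)cc2)C1C(=O)OCC
F2 | step 5 | ethyl 4-iodo-1-tosyl-3-tricosyl-1H-pyrrole-2-carboxylate | CCCCCCCCCCCCCCCCCCCCCCCc1c(I)cn(S(=O)(=O)c2ccc(C)cc2)c1C(=O)OCC
F3 | step 3 | ethyl 3-[(trimethylsilyl)ethynyl]hexacos-2-enoate (E/Z mixture) | CCCCCCCCCCCCCCCCCCCCCCCC(C#C[Si](C)(C)C)=CC(=O)OCC
F4 | step 3 | ethyl 2,3-dihydroxy-3-[(trimethylsilyl)ethynyl]hexacosanoate (diastereomer mixture) | CCCCCCCCCCCCCCCCCCCCCCCC(O)(C#C[Si](C)(C)C)C(O)C(=O)OCC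
F5 | step 3 | ethyl 5-tricosyl-5-[(trimethylsilyl)ethynyl]-1,3,2-dioxathiolane-4-carboxylate 2-oxide (diastereomer mixture) | CCCCCCCCCCCCCCCCCCCCCCCC1(C#C[Si](C)(C)C)OS(=O)OC1C(=O)OCC
F6 | step 3 | ethyl 2-azido-3-hydroxy-3-[(trimethylsilyl)ethynyl]hexacosanoate (diastereomer mixture) | CCCCCCCCCCCCCCCCCCCCCCCC(O)(C#C[Si](C)(C)C)C(N=[N+]=[N-])C(=O)OCC
F7 | step 3 | ethyl 2-amino-3-hydroxy-3-[(trimethylsilyl)ethynyl]hexacosanoate (diastereomer mixture) | CCCCCCCCCCCCCCCCCCCCCCCC(O)(C#C[Si](C)(C)C)C(N)C(=O)OCC
F8 | step 4 | hexacos-1-yn-3-one | CCCCCCCCCCCCCCCCCCCCCCCC(=O)C#C
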